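## Retrosynthetic overview

- Ring C is opened at O1–C2. C2 and C4 are both benzylic, oxygen-bearing carbons in a 1,3-relation between ring B and ring A, so the 2,4-trans flavan-4-ol is an anti-1,3-diarylpropane-1,3-diol in which the ring-A phenol oxygen (O1) replaces the C2 hydroxyl with inversion and C4–OH is left alone.
- The anti diol comes from a 1,3-diketone: catalyst-controlled transfer hydrogenation of the ring-B carbonyl, then hydroxyl-directed anti reduction of the ring-A carbonyl (C4).
- The diketone (C2–C3 bond) comes from an O-to-C aroyl shift of a 4-(pivaloyloxy)benzoate sitting on the oxygen that becomes O1.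
- The C8 prenyl carbon is para to O5, so prenyl is relayed from an O5 prenyl ether by Claisen–Cope rearrangement on the symmetric 2',6'-dihydroxy-4'-methoxyacetophenone core, before the aroyl shift.
- Ring order: rings A and B are bought; ring C (the pyran) is the only ring made, and it is closed last.

Key step: step 10

Remark: the SMILES is read as (2S,4R), with the 2-aryl group and the 4-hydroxyl trans on ring C. Prenyl = 3-methylbut-2-enyl, Piv = pivaloyl, TIPS = triisopropylsilyl.

## Route

Step 1
Reactants: 1 4-hydroxybenzoic acid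
Product: 2 4-(pivaloyloxy)benzoic acid
Conditions: PivCl (1.1 equiv), NaOH (aq., 2.2 equiv), THF/H2O, 0 °C; then HCl to pH 2
Reagents that add atoms: pivaloyl chloride CC(C)(C)C(Cl)=O
Why: Schotten–Baumann acylation: the phenoxide is acylated by pivaloyl chloride, any mixed anhydride formed at the carboxylate is hydrolysed in the aqueous base, and the hindered aryl pivalate survives the cold work-up.

Step 2
Reactants: 2 4-(pivaloyloxy)benzoic acid
Product: 3 4-(pivaloyloxy)benzoyl chloride
Conditions: (COCl)2, DMF (cat.), CH2Cl2, 0 °C to rt; evaporated and used crude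
Reagents that add atoms: oxalyl chloride O=C(Cl)C(Cl)=O
Why: Acid chloride formation through the DMF-derived chloroiminium (Vilsmeier-type) activator; the aryl pivalate is inert and the by-products are gases.

Step 3
Reactants: 4 2',6'-dihydroxy-4'-methoxyacetophenone; 5 prenyl bromide
Product: 6 1-[2-hydroxy-4-methoxy-6-(3-methylbut-2-enyloxy)phenyl]ethanone
Conditions: K2CO3 (1.1 equiv), acetone, reflux
Reagents that add atoms: none
Why: Williamson ether synthesis: the two hydroxyls of 4 are equivalent by symmetry, and after the first O-alkylation the remaining hydroxyl is locked in a hydrogen bond to the acetyl carbonyl and is far less nucleophilic, so one equivalent of bromide should stop at the mono-ether.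

Step 4
Reactants: 6 1-[2-hydroxy-4-methoxy-6-(3-methylbut-2-enyloxy)phenyl]ethanone; 3 4-(pivaloyloxy)benzoyl chloride
Product: 7 2-acetyl-5-methoxy-3-(3-methylbut-2-enyloxy)phenyl 4-(pivaloyloxy)benzoate
Conditions: Et3N, DMAP (cat.), CH2Cl2, 0 °C to rt
Reagents that add atoms: none
Why: DMAP-catalysed O-acylation (esterification) of the chelated phenol through the acylpyridinium ion; this ester is the substrate for the later acyl shift and marks the oxygen that becomes O1, while the allylic ether and the pivalate are untouched.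

Step 5
Reactants: 7 2-acetyl-5-methoxy-3-(3-methylbut-2-enyloxy)phenyl 4-(pivaloyloxy)benzoate
Product: 10 2-acetyl-3-hydroxy-5-methoxy-6-(3-methylbut-2-enyl)phenyl 4-(pivaloyloxy)benzoate, via ortho-dienone 8 (not isolated), via para-dienone 9 (not isolated)
Conditions: Eu(fod)3 (10 mol%), NaHCO3, CHCl3, 65 °C (sealed tube)
Reagents that add atoms: none
Why: Lewis-acid-catalysed aromatic Claisen rearrangement followed by Cope rearrangement (para-Claisen–Cope): europium chelated between the acetyl and ether oxygens accelerates the first [3,3] shift to ortho-dienone 8, a second [3,3] shift carries the allyl unit on to the carbon para to the original ether oxygen (para-dienone 9, prenyl no longer inverted), and enolisation should give the phenol with the prenyl group between the aroyloxy and methoxy carbons.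

Step 6
Reactants: 10 2-acetyl-3-hydroxy-5-methoxy-6-(3-methylbut-2-enyl)phenyl 4-(pivaloyloxy)benzoate
Product: 11 2-acetyl-5-methoxy-6-(3-methylbut-2-enyl)-3-(triisopropylsilyloxy)phenyl 4-(pivaloyloxy)benzoate
Conditions: TIPSOTf, 2,6-lutidine, CH2Cl2, −78 to 0 °C
Reagents that add atoms: triisopropylsilyl trifluoromethanesulfonate CC(C)[Si](OS(=O)(=O)C(F)(F)F)(C(C)C)C(C)C
Why: Silyl ether formation with the reactive silyl triflate, needed because the phenol is hydrogen-bonded to the acetyl group; the bulky TIPS group masks O5 so that O1 is the only free phenol at the ring closure, and it should survive base, mild acid and the Mitsunobu reagents.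

Step 7
Reactants: 11 2-acetyl-5-methoxy-6-(3-methylbut-2-enyl)-3-(triisopropylsilyloxy)phenyl 4-(pivaloyloxy)benzoate
Product: 12 1-[2-hydroxy-4-methoxy-3-(3-methylbut-2-enyl)-6-(triisopropylsilyloxy)phenyl]-3-[4-(pivaloyloxy)phenyl]propane-1,3-dione
Conditions: LiN(SiMe3)2 (LiHMDS, 3 equiv), THF, −78 °C to rt; aq. NH4Cl quench at 0 °C
Reagents that add atoms: none
Why: Baker–Venkataraman rearrangement: the lithium enolate of the acetyl group attacks the neighbouring aryl ester carbonyl in an intramolecular Claisen condensation through a six-membered transition state and the aroyl group moves from oxygen to carbon, which makes the C2–C3 bond of the future ring C and frees the O1 phenol beside the prenyl group; the non-nucleophilic amide base spares the pivalate and the buffered quench avoids cyclodehydration to a flavone.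

Step 8
Reactants: 12 1-[2-hydroxy-4-methoxy-3-(3-methylbut-2-enyl)-6-(triisopropylsilyloxy)phenyl]-3-[4-(pivaloyloxy)phenyl]propane-1,3-dione
Product: 13 (R)-3-hydroxy-1-[2-hydroxy-4-methoxy-3-(3-methylbut-2-enyl)-6-(triisopropylsilyloxy)phenyl]-3-[4-(pivaloyloxy)phenyl]propan-1-one
Conditions: RuCl[(R,R)-TsDPEN](p-cymene) (2 mol%), HCO2H/Et3N (5:2), CH2Cl2, 25 °C; stopped at the monoalcohol
Reagents that add atoms: none
Why: Noyori asymmetric transfer hydrogenation, a known way to mono-reduce 1,3-diaryl 1,3-diketones: the ruthenium hydride of the (R,R)-TsDPEN ligand, the hand that gives (R)-1-arylethanols, delivers hydride and proton to the ring-B carbonyl through the six-membered outer-sphere transition state with the aryl group beside the η6-arene and so sets the (R)-carbinol, while the ring-A carbonyl is flanked by two ortho substituents and tied up in a hydrogen bond to the phenol and should stay.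

Step 9
Reactants: 13 (R)-3-hydroxy-1-[2-hydroxy-4-methoxy-3-(3-methylbut-2-enyl)-6-(triisopropylsilyloxy)phenyl]-3-[4-(pivaloyloxy)phenyl]propan-1-one
Product: 14 (1R,3R)-1-[2-hydroxy-4-methoxy-3-(3-methylbut-2-enyl)-6-(triisopropylsilyloxy)phenyl]-3-[4-(pivaloyloxy)phenyl]propane-1,3-diol (anti)
Conditions: Me4NBH(OAc)3 (5 equiv), MeCN/AcOH (3:1), −35 °C, short contact; cold aq. NaHCO3 quench
Reagents that add atoms: none
Why: Evans–Saksena hydroxyl-directed reduction: the ring-B hydroxyl exchanges onto boron and the resulting alkoxy(diacetoxy)borohydride delivers hydride intramolecularly through a chair six-membered transition state to the acid-activated ketone, so the new C4 hydroxyl is 1,3-anti to the (R)-carbinol, i.e. (R); low temperature, short contact and a cold basic quench protect the acid-sensitive electron-rich benzylic alcohol.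

Step 10
Reactants: 14 (1R,3R)-1-[2-hydroxy-4-methoxy-3-(3-methylbut-2-enyl)-6-(triisopropylsilyloxy)phenyl]-3-[4-(pivaloyloxy)phenyl]propane-1,3-diol
Product: 16 (2S,4R)-7-methoxy-8-(3-methylbut-2-enyl)-2-[4-(pivaloyloxy)phenyl]-5-(triisopropylsilyloxy)chroman-4-ol (2,4-trans), via alkoxyphosphonium phenoxide zwitterion 15 (not isolated)
Conditions: PPh3 (1.3 equiv), DIAD (1.2 equiv, slow addition), THF/toluene, 0 °C, 0.01 M
Reagents that add atoms: none
Why: Proposed new method: the PPh3–DIAD betaine deprotonates the ring-A phenol and converts the ring-B carbinol into its alkoxyphosphonium ion (zwitterion 15), which the phenoxide oxygen displaces from the rear to form the O1–C2 bond with release of Ph3P=O. The closest known reaction type is the Mitsunobu cycloetherification of 2-(3-aryl-3-hydroxypropyl)phenols to flavans and of β-hydroxy 2'-hydroxyaryl ketones to flavanones, here extended to an unprotected anti-1,3-diol carrying a trioxygenated ring A. Ring C, the pyran, closes in the 6-exo-tet mode. C2 becomes (S) by SN2 inversion of the (R)-carbinol set in step 8, while C4 keeps the (R) configuration from step 9, so the anti diol maps onto the 2,4-trans product that hydride reduction of a flavanone does not deliver. The step needs activation of the ring-B carbinol rather than the C4 carbinol and no ionisation at either benzylic carbon: the C4 hydroxyl lies between two ortho substituents and is hydrogen-bonded to the phenol, closure from an activated C4 would need a four-membered ring and phosphonium exchange can return that material, O5 is silylated so only O1 can attack, and the electron-withdrawing 4'-pivaloyloxy group disfavours a C2 cation. Slow addition of DIAD to a cold, dilute solution keeps the betaine concentration low, which should suppress loss of the C4 oxygen through an ortho-quinone methide and spare the prenyl alkene.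

Step 11
Reactants: 16 (2S,4R)-7-methoxy-8-(3-methylbut-2-enyl)-2-[4-(pivaloyloxy)phenyl]-5-(triisopropylsilyloxy)chroman-4-ol
Product: 17 (2S,4R)-7-methoxy-8-(3-methylbut-2-enyl)-2-[4-(pivaloyloxy)phenyl]chroman-4,5-diol
Conditions: TBAF (1.1 equiv), AcOH (1.1 equiv), THF, 0 °C; pH 7 buffer work-up, Et3N-washed silica
Reagents that add atoms: none
Why: Fluoride-mediated desilylation driven by the Si–F bond; the acetic acid buffer keeps the medium near neutral so that the aryl pivalate and the labile C4 benzylic alcohol are not attacked, and no stereocentre is involved.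

Step 12
Reactants: 17 (2S,4R)-7-methoxy-8-(3-methylbut-2-enyl)-2-[4-(pivaloyloxy)phenyl]chroman-4,5-diol
Product: 18 (2S,4R)-4,5,4'-trihydroxy-7-methoxy-8-prenylflavan (target)
Conditions: K2CO3 (0.3 equiv), MeOH, 0 °C, brief; pH 7 phosphate buffer, Et3N-washed silica
Reagents that add atoms: none
Why: Base-catalysed transesterification (methanolysis) of the aryl pivalate, the only ester left and one with a phenoxide leaving group; cold, brief exposure and a neutral work-up avoid phenoxide-assisted ionisation at C4, so both stereocentres should be retained.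

## Compound list

1 | 4-hydroxybenzoic acid | OC(=O)c1ccc(O)cc1 | starting material
2 | 4-(pivaloyloxy)benzoic acid | CC(C)(C)C(=O)Oc1ccc(cc1)C(O)=O | intermediate
3 | 4-(pivaloyloxy)benzoyl chloride | CC(C)(C)C(=O)Oc1ccc(cc1)C(Cl)=O | intermediate
4 | 2',6'-dihydroxy-4'-methoxyacetophenone | CC(=O)c1c(O)cc(OC)cc1O | starting material
5 | prenyl bromide (1-bromo-3-methylbut-2-ene) | CC(C)=CCBr | starting material
6 | 1-[2-hydroxy-4-methoxy-6-(3-methylbut-2-enyloxy)phenyl]ethanone | CC(=O)c1c(O)cc(OC)cc1OCC=C(C)C | intermediate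
7 | 2-acetyl-5-methoxy-3-(3-methylbut-2-enyloxy)phenyl 4-(pivaloyloxy)benzoate | CC(=O)c1c(OC(=O)c2ccc(OC(=O)C(C)(C)C)cc2)cc(OC)cc1OCC=C(C)C | intermediate
8 | ortho-dienone: 2-acetyl-5-methoxy-4-(2-methylbut-3-en-2-yl)-3-oxocyclohexa-1,5-dien-1-yl 4-(pivaloyloxy)benzoate (racemic at the sp3 ring carbon) | CC(=O)C1=C(OC(=O)c2ccc(OC(=O)C(C)(C)C)cc2)C=C(OC)C(C(C)(C)C=C)C1=O | intermediate
9 | para-dienone: 2-acetyl-5-methoxy-6-(3-methylbut-2-enyl)-3-oxocyclohexa-1,4-dien-1-yl 4-(pivaloyloxy)benzoate (racemic at the sp3 ring carbon) | CC(=O)C1=C(OC(=O)c2ccc(OC(=O)C(C)(C)C)cc2)C(CC=C(C)C)C(OC)=CC1=O | intermediate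
10 | 2-acetyl-3-hydroxy-5-methoxy-6-(3-methylbut-2-enyl)phenyl 4-(pivaloyloxy)benzoate | CC(=O)c1c(OC(=O)c2ccc(OC(=O)C(C)(C)C)cc2)c(CC=C(C)C)c(OC)cc1O | intermediate
11 | 2-acetyl-5-methoxy-6-(3-methylbut-2-enyl)-3-(triisopropylsilyloxy)phenyl 4-(pivaloyloxy)benzoate | CC(=O)c1c(OC(=O)c2ccc(OC(=O)C(C)(C)C)cc2)c(CC=C(C)C)c(OC)cc1O[Si](C(C)C)(C(C)C)C(C)C | intermediate
12 | 1-[2-hydroxy-4-methoxy-3-(3-methylbut-2-enyl)-6-(triisopropylsilyloxy)phenyl]-3-[4-(pivaloyloxy)phenyl]propane-1,3-dione | CC(C)(C)C(=O)Oc1ccc(cc1)C(=O)CC(=O)c1c(O)c(CC=C(C)C)c(OC)cc1O[Si](C(C)C)(C(C)C)C(C)C | intermediate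
13 | (R)-3-hydroxy-1-[2-hydroxy-4-methoxy-3-(3-methylbut-2-enyl)-6-(triisopropylsilyloxy)phenyl]-3-[4-(pivaloyloxy)phenyl]propan-1-one | CC(C)(C)C(=O)Oc1ccc(cc1)[C@H](O)CC(=O)c1c(O)c(CC=C(C)C)c(OC)cc1O[Si](C(C)C)(C(C)C)C(C)C | intermediate
14 | (1R,3R)-anti-1-[2-hydroxy-4-methoxy-3-(3-methylbut-2-enyl)-6-(triisopropylsilyloxy)phenyl]-3-[4-(pivaloyloxy)phenyl]propane-1,3-diol | CC(C)(C)C(=O)Oc1ccc(cc1)[C@H](O)C[C@@H](O)c1c(O)c(CC=C(C)C)c(OC)cc1O[Si](C(C)C)(C(C)C)C(C)C | intermediate
15 | alkoxyphosphonium phenoxide zwitterion of 14 (triphenylphosphonio group on the ring-B carbinol oxygen, ring-A phenoxide) | CC(C)(C)C(=O)Oc1ccc(cc1)[C@H](O[P+](c1ccccc1)(c1ccccc1)c1ccccc1)C[C@@H](O)c1c([O-])c(CC=C(C)C)c(OC)cc1O[Si](C(C)C)(C(C)C)C(C)C | intermediate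
16 | (2S,4R)-2,4-trans-7-methoxy-8-(3-methylbut-2-enyl)-2-[4-(pivaloyloxy)phenyl]-5-(triisopropylsilyloxy)chroman-4-ol | COc1cc(O[Si](C(C)C)(C(C)C)C(C)C)c2c(c1CC=C(C)C)O[C@H](c1ccc(OC(=O)C(C)(C)C)cc1)C[C@H]2O | intermediate
17 | (2S,4R)-7-methoxy-8-(3-methylbut-2-enyl)-2-[4-(pivaloyloxy)phenyl]chroman-4,5-diol | COc1cc(O)c2c(c1CC=C(C)C)O[C@H](c1ccc(OC(=O)C(C)(C)C)cc1)C[C@H]2O | intermediate
18 | (2S,4R)-4,5,4'-trihydroxy-7-methoxy-8-prenylflavan | COc1cc(O)c2c(c1CC=C(C)C)O[C@H](c1ccc(O)cc1)C[C@H]2O | target

## Step count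

Total step count: 12.
Longest linear sequence: 11 steps (steps 1, 2 and 4 to 12, from 4-hydroxybenzoic acid 1 to 18); the ring-A line from 4 is 10 steps.

## Steps most likely to fail, with fallbacks

1. Step 10 (proposed new method). What may go wrong: competitive activation of the C4 hydroxyl followed by phenoxide-assisted loss of that oxygen (ortho-quinone methide pathway or elimination), or partial ionisation at C2 that erodes the inversion. The fallback uses known chemistry, closes ring C first, sets out from hydroxy ketone 13 and comes back to the route at target 18. Mitsunobu cyclisation of 13 (PPh3, DIAD, THF, 0 °C), the established flavanone-forming closure of β-hydroxy 2'-hydroxyaryl ketones with inversion, should give (2S)-7-methoxy-8-prenyl-4'-pivaloyloxy-5-(triisopropylsilyloxy)flavanone F1. Reduction with NaBH4 (MeOH/THF, −20 °C) should give the 2,4-cis alcohol (2S,4S)-7-methoxy-8-prenyl-4'-pivaloyloxy-5-(triisopropylsilyloxy)flavan-4-ol F2. Mitsunobu inversion at C4 with 4-nitrobenzoic acid (PPh3, DIAD, toluene, −20 °C) should give the 2,4-trans ester (2S,4R)-7-methoxy-8-prenyl-4'-pivaloyloxy-5-(triisopropylsilyloxy)flavan-4-yl 4-nitrobenzoate F3. K2CO3 in MeOH at 0 °C should remove both esters to give (2S,4R)-7-methoxy-8-prenyl-5-(triisopropylsilyloxy)flavan-4,4'-diol F4, and TBAF/AcOH in THF at 0 °C then gives 18.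

2. Step 9. What may go wrong: slow hydride transfer to the chelated, di-ortho-substituted ring-A carbonyl; acid-induced ionisation of the new electron-rich benzylic C–O bond (over-reduction or epimerisation at C4); or dehydration of the β-hydroxy ketone towards the chalcone. The fallback replaces acid-mediated hydride delivery by an acid-free Evans–Tishchenko reduction, sets out from 13 and comes back at diol 14. Samarium diiodide SmI2 (cat.) with isobutyraldehyde in THF at −10 °C should transfer hydride from the samarium-bound hemiacetal to the ketone and give the anti monoester (1R,3R)-3-hydroxy-3-[2-hydroxy-4-methoxy-3-prenyl-6-(triisopropylsilyloxy)phenyl]-1-[4-(pivaloyloxy)phenyl]propyl 2-methylpropanoate F5. K2CO3 in MeOH should remove both acyl groups to give (1R,3R)-1-[2-hydroxy-4-methoxy-3-prenyl-6-(triisopropylsilyloxy)phenyl]-3-(4-hydroxyphenyl)propane-1,3-diol F6. One equivalent of PivCl with Et3N in CH2Cl2 at −40 °C should re-acylate only the unhindered 4'-phenol and return 14.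

3. Step 5. What may go wrong: arrest at the ortho stage by early enolisation, which leaves a reverse-prenyl group on the wrong carbon, or Lewis-acid cleavage of the prenyl ether. The fallback puts prenyl on carbon directly, sets out from acetophenone 4 (with 5 and 3) and comes back at silyl ether 11. C-Prenylation of 4 with 5 in aq. KOH at 0 °C should give 1-[2,6-dihydroxy-4-methoxy-3-(3-methylbut-2-enyl)phenyl]ethanone F7. One equivalent of TIPSOTf with 2,6-lutidine at −78 °C should silylate the hydroxyl remote from the prenyl group and give 1-[2-hydroxy-4-methoxy-3-(3-methylbut-2-enyl)-6-(triisopropylsilyloxy)phenyl]ethanone F8. Aroylation of the remaining chelated hydroxyl with 3 (NaH, THF, or Et3N/DMAP) then gives 11.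

Further compounds

F1 | step 10 | (2S)-7-methoxy-8-prenyl-4'-pivaloyloxy-5-(triisopropylsilyloxy)flavanone | COc1cc(O[Si](C(C)C)(C(C)C)C(C)C)c2c(c1CC=C(C)C)O[C@H](c1ccc(OC(=O)C(C)(C)C)cc1)CC2=O
F2 | step 10 | (2S,4S)-2,4-cis-7-methoxy-8-prenyl-4'-pivaloyloxy-5-(triisopropylsilyloxy)flavan-4-ol | COc1cc(O[Si](C(C)C)(C(C)C)C(C)C)c2c(c1CC=C(C)C)O[C@H](c1ccc(OC(=O)C(C)(C)C)cc1)C[C@@H]2O
F3 | step 10 | (2S,4R)-7-methoxy-8-prenyl-4'-pivaloyloxy-5-(triisopropylsilyloxy)flavan-4-yl 4-nitrobenzoate | COc1cc(O[Si](C(C)C)(C(C)C)C(C)C)c2c(c1CC=C(C)C)O[C@H](c1ccc(OC(=O)C(C)(C)C)cc1)C[C@H]2OC(=O)c1ccc(cc1)[N+](=O)[O-]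
F4 | step 10 | (2S,4R)-7-methoxy-8-prenyl-5-(triisopropylsilyloxy)flavan-4,4'-diol | COc1cc(O[Si](C(C)C)(C(C)C)C(C)C)c2c(c1CC=C(C)C)O[C@H](c1ccc(O)cc1)C[C@H]2O
F5 | step 9 | (1R,3R)-3-hydroxy-3-[2-hydroxy-4-methoxy-3-prenyl-6-(triisopropylsilyloxy)phenyl]-1-[4-(pivaloyloxy)phenyl]propyl 2-methylpropanoate | CC(C)(C)C(=O)Oc1ccc(cc1)[C@H](OC(=O)C(C)C)C[C@@H](O)c1c(O)c(CC=C(C)C)c(OC)cc1O[Si](C(C)C)(C(C)C)C(C)C
F6 | step 9 | (1R,3R)-1-[2-hydroxy-4-methoxy-3-prenyl-6-(triisopropylsilyloxy)phenyl]-3-(4-hydroxyphenyl)propane-1,3-diol | Oc1ccc(cc1)[C@H](O)C[C@@H](O)c1c(O)c(CC=C(C)C)c(OC)cc1O[Si](C(C)C)(C(C)C)C(C)C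
F7 | step 5 | 1-[2,6-dihydroxy-4-methoxy-3-(3-methylbut-2-enyl)phenyl]ethanone | CC(=O)c1c(O)cc(OC)c(CC=C(C)C)c1O
F8 | step 5 | 1-[2-hydroxy-4-methoxy-3-(3-methylbut-2-enyl)-6-(triisopropylsilyloxy)phenyl]ethanone | CC(=O)c1c(O)c(CC=C(C)C)c(OC)cc1O[Si](C(C)C)(C(C)C)C(C)C
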